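**Retrosynthetic overview**
1. Target ⇐ peri-selective 5-O-demethylation and hydrogenolysis of the two benzyl ethers of a 3-hydroxy-5,6,7,8-tetramethoxyflavone carrying a 3',4'-bis(benzyloxy) B ring.
2. Flavonol ⇐ flavone (C2=C3 epoxidation, acid isomerisation) ⇐ 2'-hydroxychalcone (oxidative cyclisation); the pyranone C ring is closed last, onto intact A and B rings.
3. Chalcone ⇐ Claisen–Schmidt aldol condensation (key C–C bond, Cα–Cβ) of 2-hydroxy-3,4,5,6-tetramethoxyacetophenone with 3,4-bis(benzyloxy)benzaldehyde.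
4. Acetophenone ⇐ pentamethoxybenzene (Friedel–Crafts acetylation with ortho-demethylation) ⇐ 3,4,5-trimethoxyphenol (methylation, Vilsmeier formylation, Baeyer–Villiger, methylation).

Assumption: the target SMILES has no stereocentre and no stereogenic double bond, so the compound is achiral and no enantiocontrol is needed; racemic transient intermediates are written without stereodescriptors.

**Route**

Step 1
Reactants: 1 3,4,5-trimethoxyphenol
Product: 2 1,2,3,5-tetramethoxybenzene
Conditions: MeI (1.5 eq), K2CO3 (2 eq), acetone, reflux, 12 h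
Reagents that add atoms: iodomethane, CI
Why: Williamson O-methylation (SN2 of the potassium phenoxide on MeI) is clean because the phenol is the only acidic site.

Step 2
Reactants: 2 1,2,3,5-tetramethoxybenzene
Product: 4 2,3,4,6-tetramethoxybenzaldehyde, via aryl iminium salt 3 (not isolated)
Conditions: POCl3 (1.3 eq), DMF, 0 °C → 70 °C, 3 h; then ice-water, 50 °C
Reagents that add atoms: N,N-dimethylformamide, CN(C)C=O; water, O
Why: Vilsmeier–Haack formylation can only attack the two equivalent free positions (each ortho to two OMe and para to a third), so one regioisomer results, and the deactivating iminium group prevents a second formylation.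

Step 3
Reactants: 4 2,3,4,6-tetramethoxybenzaldehyde
Product: 6 2,3,4,6-tetramethoxyphenol, via aryl formate 5 (not isolated)
Conditions: mCPBA (1.2 eq), CH2Cl2, 0 °C → rt; then MeOH, cat. conc. HCl, rt, N2
Reagents that add atoms: mCPBA, O=C(OO)c1cccc(Cl)c1
Why: Baeyer–Villiger (Dakin-type) oxidation in which the very electron-rich aryl group migrates in preference to H, and acid-catalysed methanolysis of the formate frees the phenol without exposing its air-sensitive phenoxide.

Step 4
Reactants: 6 2,3,4,6-tetramethoxyphenol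
Product: 7 pentamethoxybenzene
Conditions: MeI (1.5 eq), K2CO3 (2 eq), acetone, reflux, N2
Reagents that add atoms: iodomethane, CI
Why: Williamson O-methylation of the single phenol.

Step 5
Reactants: 7 pentamethoxybenzene
Product: 9 1-(2-hydroxy-3,4,5,6-tetramethoxyphenyl)ethan-1-one, via 2,3,4,5,6-pentamethoxyacetophenone 8 (not isolated)
Conditions: AcCl (1.2 eq), AlCl3 (2.5 eq), CH2Cl2, 0 °C → rt, 4–6 h; then ice/2 M HCl
Reagents that add atoms: acetyl chloride, CC(Cl)=O
Why: Friedel–Crafts acylation at the only free ring position is followed by chelation-directed cleavage of one of the two equivalent ortho OMe groups by the ketone-bound AlCl3, so the symmetry of 8 removes any regiochemical ambiguity.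

Step 6
Reactants: 9 1-(2-hydroxy-3,4,5,6-tetramethoxyphenyl)ethan-1-one; 10 3,4-bis(benzyloxy)benzaldehyde
Product: 12 (E)-3-[3,4-bis(benzyloxy)phenyl]-1-(2-hydroxy-3,4,5,6-tetramethoxyphenyl)prop-2-en-1-one, via aldol adduct 11 (not isolated)
Conditions: KOH (50% aq, 10 eq), EtOH, rt, 36–48 h; then cold 2 M HCl to pH 3
Reagents that add atoms: none
Why: Claisen–Schmidt crossed aldol condensation in which only ketone 9 can enolise and aldehyde 10 cannot, with E1cB dehydration of the aldol giving the thermodynamically favoured E-enone.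

Step 7
Reactants: 12 (E)-3-[3,4-bis(benzyloxy)phenyl]-1-(2-hydroxy-3,4,5,6-tetramethoxyphenyl)prop-2-en-1-one
Product: 14 2-[3,4-bis(benzyloxy)phenyl]-5,6,7,8-tetramethoxy-4H-chromen-4-one, via flavanone 13 (not isolated)
Conditions: I2 (10 mol %), DMSO, 130 °C, 2–3 h
Reagents that add atoms: none
Why: oxa-Michael ring closure of the 2'-phenol gives the flavanone, which undergoes iodine-catalysed dehydrogenation with DMSO as terminal oxidant to the 4-pyranone, and the short time with catalytic iodine should spare the benzyl and methyl ethers.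

Step 8
Reactants: 14 2-[3,4-bis(benzyloxy)phenyl]-5,6,7,8-tetramethoxy-4H-chromen-4-one
Product: 16 2-[3,4-bis(benzyloxy)phenyl]-3-hydroxy-5,6,7,8-tetramethoxy-4H-chromen-4-one, via flavone epoxide 15 (not isolated)
Conditions: DMDO (ca. 0.08 M in acetone, 3 eq in portions), CH2Cl2, 0 °C → rt, 24–48 h, dark; evaporate; then p-TsOH·H2O (5 mol %), CH2Cl2, rt, 1 h
Reagents that add atoms: dimethyldioxirane, CC1(C)OO1
Why: neutral electrophilic epoxidation of the enol-ether-like C2=C3 bond, then acid-catalysed opening at C2 (oxocarbenium) and loss of H-3 gives the 3-hydroxyflavone without the aurone diversion that 6'-methoxychalcones suffer under alkaline peroxide; no stereocentre survives.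

Step 9
Reactants: 16 2-[3,4-bis(benzyloxy)phenyl]-3-hydroxy-5,6,7,8-tetramethoxy-4H-chromen-4-one
Product: 17 2-(3,4-dihydroxyphenyl)-3-hydroxy-5,6,7,8-tetramethoxy-4H-chromen-4-one
Conditions: H2 (1 atm), 10% Pd/C, THF/MeOH 1:1, rt, 4–6 h
Reagents that add atoms: none
Why: catalytic hydrogenolysis cleaves the two benzyl aryl ethers while the methyl ethers and the pyranone C2=C3 bond (a vinylogous ester) are inert at 1 atm.

Step 10
Reactants: 17 2-(3,4-dihydroxyphenyl)-3-hydroxy-5,6,7,8-tetramethoxy-4H-chromen-4-one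
Product: 18 2-(3,4-dihydroxyphenyl)-3,5-dihydroxy-6,7,8-trimethoxy-4H-chromen-4-one (3,5,3',4'-tetrahydroxy-6,7,8-trimethoxyflavone)
Conditions: BCl3 (1 M in CH2Cl2, 5 eq), CH2Cl2, −78 °C → 0 °C, 2–3 h; then ice-water, 1 M HCl, rt
Reagents that add atoms: none
Why: chelation-controlled Lewis-acid ether cleavage in which boron bound at the C4 carbonyl activates only the peri 5-OMe, and at or below 0 °C the 6-, 7- and 8-OMe groups are expected to remain intact.

**Compound list**
1 | 3,4,5-trimethoxyphenol | COc1cc(O)cc(OC)c1OC | starting material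
2 | 1,2,3,5-tetramethoxybenzene | COc1cc(OC)c(OC)c(OC)c1 | intermediate
3 | N,N-dimethyl-(2,3,4,6-tetramethoxyphenyl)methaniminium chloride | C[N+](C)=Cc1c(OC)cc(OC)c(OC)c1OC.[Cl-] | intermediate (not isolated)
4 | 2,3,4,6-tetramethoxybenzaldehyde | COc1cc(OC)c(C=O)c(OC)c1OC | intermediate
5 | 2,3,4,6-tetramethoxyphenyl formate | O=COc1c(OC)cc(OC)c(OC)c1OC | intermediate (not isolated)
6 | 2,3,4,6-tetramethoxyphenol | Oc1c(OC)cc(OC)c(OC)c1OC | intermediate
7 | pentamethoxybenzene | COc1cc(OC)c(OC)c(OC)c1OC | intermediate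
8 | 1-(2,3,4,5,6-pentamethoxyphenyl)ethan-1-one | CC(=O)c1c(OC)c(OC)c(OC)c(OC)c1OC | intermediate (not isolated)
9 | 1-(2-hydroxy-3,4,5,6-tetramethoxyphenyl)ethan-1-one | CC(=O)c1c(O)c(OC)c(OC)c(OC)c1OC | intermediate
10 | 3,4-bis(benzyloxy)benzaldehyde | O=Cc1ccc(OCc2ccccc2)c(OCc2ccccc2)c1 | starting material
11 | 3-[3,4-bis(benzyloxy)phenyl]-3-hydroxy-1-(2-hydroxy-3,4,5,6-tetramethoxyphenyl)propan-1-one (racemic) | COc1c(OC)c(OC)c(C(=O)CC(O)c2ccc(OCc3ccccc3)c(OCc3ccccc3)c2)c(O)c1OC | intermediate (not isolated)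
12 | (E)-3-[3,4-bis(benzyloxy)phenyl]-1-(2-hydroxy-3,4,5,6-tetramethoxyphenyl)prop-2-en-1-one | COc1c(OC)c(OC)c(C(=O)/C=C/c2ccc(OCc3ccccc3)c(OCc3ccccc3)c2)c(O)c1OC | intermediate
13 | 2-[3,4-bis(benzyloxy)phenyl]-5,6,7,8-tetramethoxychroman-4-one (racemic) | COc1c(OC)c(OC)c2c(c1OC)OC(c1ccc(OCc3ccccc3)c(OCc3ccccc3)c1)CC2=O | intermediate (not isolated)
14 | 2-[3,4-bis(benzyloxy)phenyl]-5,6,7,8-tetramethoxy-4H-chromen-4-one | COc1c(OC)c(OC)c2c(=O)cc(-c3ccc(OCc4ccccc4)c(OCc4ccccc4)c3)oc2c1OC | intermediate
15 | 2-[3,4-bis(benzyloxy)phenyl]-2,3-epoxy-5,6,7,8-tetramethoxychroman-4-one (racemic; epoxide fusion necessarily cis) | COc1c(OC)c(OC)c2c(c1OC)OC1(c3ccc(OCc4ccccc4)c(OCc4ccccc4)c3)OC1C2=O | intermediate (not isolated)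
16 | 2-[3,4-bis(benzyloxy)phenyl]-3-hydroxy-5,6,7,8-tetramethoxy-4H-chromen-4-one | COc1c(OC)c(OC)c2c(=O)c(O)c(-c3ccc(OCc4ccccc4)c(OCc4ccccc4)c3)oc2c1OC | intermediate
17 | 2-(3,4-dihydroxyphenyl)-3-hydroxy-5,6,7,8-tetramethoxy-4H-chromen-4-one | COc1c(OC)c(OC)c2c(=O)c(O)c(-c3ccc(O)c(O)c3)oc2c1OC | intermediate
18 | 2-(3,4-dihydroxyphenyl)-3,5-dihydroxy-6,7,8-trimethoxy-4H-chromen-4-one | COc1c(OC)c(O)c2c(=O)c(O)c(-c3ccc(O)c(O)c3)oc2c1OC | target

**Summary**
Total step count: 10. Longest linear sequence: 10 steps (1 → 18); aldehyde 10 enters at step 6.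

Steps most likely to fail:

Step 5 (acylation with in-flask demethylation). AlCl3 may also cleave internal methoxy groups of the polymethoxyarene or give mixtures of 8 and 9. The fallback sets out from 7 and separates C–C bond formation from demethylation. Deprotonate 7 with n-BuLi/TMEDA in THF at 0 °C (the single ring H is flanked by two OMe, directed ortho-metalation) to give pentamethoxyphenyllithium F1. Add N-methoxy-N-methylacetamide at −78 °C to form the chelated tetrahedral adduct lithium 1-[methoxy(methyl)amino]-1-(pentamethoxyphenyl)ethan-1-olate F2. Aqueous NH4Cl work-up collapses it to ketone 8, which is isolated here. Treat 8 with BCl3 (1.1 eq, CH2Cl2, −78 → 0 °C) for clean mono ortho-demethylation; the route is rejoined at 9.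

Step 8 (DMDO epoxidation and isomerisation). The epoxidation may be slow, and the benzyl ethers or the electron-rich rings may be oxidised competitively. The fallback sets out from 14 and installs the 3-oxygen by anionic chemistry. LDA (1.2 eq, THF, −78 °C) removes H-3 to give 2-[3,4-bis(benzyloxy)phenyl]-3-lithio-5,6,7,8-tetramethoxy-4H-chromen-4-one F3. Trapping with B(OMe)3 at −78 °C gives dimethyl {2-[3,4-bis(benzyloxy)phenyl]-5,6,7,8-tetramethoxy-4-oxo-4H-chromen-3-yl}boronate F4. Oxidation with 30% H2O2/AcOH at 0 °C converts C–B to C–OH; the route is rejoined at 16.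

Step 10 (selective 5-O-demethylation of the free triol). Risks are over-demethylation at C6 once the 5-oxygen is metal-bound, incomplete reaction because the carbonyl is already chelated by the 3-oxygen, and tenacious borate complexes of the catechol. The fallback sets out from 16 and reverses the order of the end game. Treat 16 with anhydrous AlCl3 (3 eq) in MeCN at rt, where the moderated Lewis acid cleaves only the carbonyl-chelated 5-OMe and the remote benzyl ethers are not activated. This gives 2-[3,4-bis(benzyloxy)phenyl]-3,5-dihydroxy-6,7,8-trimethoxy-4H-chromen-4-one F5, which is non-polar and easy to purify by chromatography. Hydrogenolysis (H2, 10% Pd/C, THF/MeOH, rt) then gives the target by filtration and evaporation; the route is rejoined at 18, bypassing 17.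

**Further compounds**
F1 | step 5 | pentamethoxyphenyllithium | [Li]c1c(OC)c(OC)c(OC)c(OC)c1OC
F2 | step 5 | lithium 1-[methoxy(methyl)amino]-1-(pentamethoxyphenyl)ethan-1-olate | CC([O-])(N(C)OC)c1c(OC)c(OC)c(OC)c(OC)c1OC.[Li+]
F3 | step 8 | 2-[3,4-bis(benzyloxy)phenyl]-3-lithio-5,6,7,8-tetramethoxy-4H-chromen-4-one | [Li]c1c(-c2ccc(OCc3ccccc3)c(OCc3ccccc3)c2)oc2c(OC)c(OC)c(OC)c(OC)c2c1=O
F4 | step 8 | dimethyl {2-[3,4-bis(benzyloxy)phenyl]-5,6,7,8-tetramethoxy-4-oxo-4H-chromen-3-yl}boronate | COB(OC)c1c(-c2ccc(OCc3ccccc3)c(OCc3ccccc3)c2)oc2c(OC)c(OC)c(OC)c(OC)c2c1=O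
F5 | step 10 | 2-[3,4-bis(benzyloxy)phenyl]-3,5-dihydroxy-6,7,8-trimethoxy-4H-chromen-4-one | COc1c(OC)c(O)c2c(=O)c(O)c(-c3ccc(OCc4ccccc4)c(OCc4ccccc4)c3)oc2c1OC
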